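The earlier runs and the new flask were generated by integration for an exercise, noise included.

In a one-step world each mole of partner fed ends as product, and the ledger needs no other column. We keep that ledger in percent of both substrates charged.

| setting | autumn | flask |
|---|---|---|
| left-handed substrate | 21 mM | 21 mM |
| right-handed substrate | 21 mM | 21 mM |
| partner | 25.2 mM (fed, over 6.0 h) | 25.2 mM (fed, over 6.0 h) |
| free catalyst | 0.42 mM | 0.42 mM |
| impurity | 98 µM | 49 µM |
| remark | run made earlier |  |
| time |  | 40 h |

autumn run (percent of the left-handed substrate and right-handed substrate together charged)

| time / h | right-handed substrate / % | left-handed product / % | left-handed substrate / % | right-handed product / % |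
|---|---|---|---|---|
| 1.00 | 50.2 | 2.7 | 47.5 | 0.4 |
| 3.00 | 49.4 | 11.8 | 37.6 | 0.2 |
| 5.00 | 49.6 | 23.5 | 27.4 | 0 |
| 8.00 | 49.4 | 32.4 | 17.0 | 0.9 |

(standard deviation of a reading: 0.3 percentage points)

- the species in which most of what was charged as left-handed substrate and right-handed substrate together, at 40 h sits (left-handed product / right-handed substrate / left-handed substrate / right-handed product)
- the largest share itself, whichever of these holds it, in percent of the left-handed substrate and right-handed substrate together charged

- free catalyst is single-handed; left-handed substrate and right-handed substrate are mirror images of each other, charged as a racemate, each of them at the stated concentration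
- the earlier runs were read with a standard deviation of 0.3 percentage points
- no earlier run changes the charge of impurity; that part of a forecast is a guess

First entry: the flask's partner comes to 60.0%, and left-handed substrate can take 50.0%. The partner charge minus the left-handed substrate charge, over both substrates charged, is 10.0%; we call it the spare partner. Any partner beyond that which idles is taken from left-handed product.

Second entry: how much idles? We assume the loss of left-handed substrate is pseudo-first-order, with a constant that follows c(partner). On paper, c(partner) is what was fed minus left-handed product. The autumn run gives, at mid-window:

early, 1.00 h to 3.00 h: constant 0.117 h⁻¹, paper partner 12.8%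

late, 5.00 h to 8.00 h: constant 0.159 h⁻¹, paper partner 32.0%

Paper partner grew 2.50-fold, the constant 1.36-fold. We hold the catalyst steady, count all early partner as working, and assume the impurity does not touch this. Then:

idle partner = late paper partner − early paper partner × constant ratio = 14.7%

This is a reading of the autumn run, and it exceeds the spare partner. If that much stays idle in the flask, left-handed product ends near 45.3%, below the 49.4% read for right-handed substrate in the autumn run. So we expect right-handed substrate to lead the flask at 40 h.

The forecast gives right-handed substrate at 49%: “right-handed substrate probably still holds the most”.

    partner + free catalyst + right-handed substrate → free catalyst + right-handed product (k = 0.186 M⁻² s⁻¹)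
    partner ⇌ dormant form (K = 23.1, k = 6.27 × 10⁻⁵ s⁻¹)
    free catalyst + impurity → spent catalyst (k = 28.8 M⁻¹ s⁻¹)
    partner + free catalyst + left-handed substrate → free catalyst + left-handed product (k = 24.4 M⁻² s⁻¹)

At 40 h the flask holds 49.4% in right-handed substrate. Its dormant form stands at 8.04 mM, or 19.2% of both substrates charged, more than the spare partner of 10.0%, and left-handed product at 39.7%. In the neighbour flask with 100 mM of partner, the spare partner is 188%. Its dormant form at 40.0 h is 73.7 mM, or 176%, less than that spare, and left-handed product leads there at 50.0%.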